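**Strategy**

In the butyrolactone, the stereocentre C-beta is flanked by two methylene carbons, C-alpha and C-gamma, and only the ring oxygen on C-gamma tells them apart. Taking that oxygen out leaves a 3-(arylmethyl)cyclobutanone with two interchangeable ring CH2 groups, so the route rests on the O–C-gamma disconnection. A catalytic asymmetric Baeyer–Villiger oxidation expands the four-membered ring to the lactone and fixes C-beta as R in one operation. The precursor is a cyclobutanone built on the allyl group of a eugenol-derived ring B that already carries the protected (1R,2R)-1-aryl-propane-1,3-diol side chain with ring C. Ring A is added afterwards by trans-selective enolate benzylation.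

Key step: step 13

**Conventions and remarks**

- Ring A is the 4-hydroxy-3-methoxybenzyl group on C-alpha, ring B the central arene on the C-beta methylene, ring C the arene on the carbinol carbon of the side chain.
- Bn = benzyl, TBS = tert-butyldimethylsilyl.
- ArB = 4-(benzyloxy)-3-methoxy-5-[(1R,2R)-1-[4-(benzyloxy)-3-methoxyphenyl]-1,3-bis(tert-butyldimethylsilyloxy)propan-2-yl]phenyl, that is ring B with its protected side chain and ring C.
- Assumption: [4-(benzyloxy)-3-methoxyphenyl]methanol (O-benzylated, reduced vanillin) is bought, as are eugenol and 4-bromo-2-methoxyphenol.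
- Assumption: the sense of induction in the oxidation is set by the choice of ligand enantiomer, both antipodes being accessible from L- or D-pipecolic acid.
- Check: the key-step ketone and lactone were compared with the target atom by atom and centre by centre. C-beta is R in lactone and target, the side chain is (1R,2R) throughout, and no structural correction was needed.
- Design choice: phenols are carried as benzyl ethers and the two alcohols as TBS ethers. At the end the silyl groups are removed before the benzyl groups, so that the benzylic alcohol never meets HF next to a free phenol.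

**Route**

Step 1
Reactants: 1 eugenol (4-allyl-2-methoxyphenol)
Product: 3 5-allyl-2-hydroxy-3-methoxybenzaldehyde, via 4-allyl-2-(hydroxymethyl)-6-methoxyphenol 2 (not isolated)
Conditions: MgCl2, Et3N, (CH2O)n, MeCN, reflux
Reagents that add atoms: paraformaldehyde (reacts as formaldehyde) C=O
Why: Magnesium-mediated ortho-formylation of a phenol (Casnati–Skattebøl reaction), in which the magnesium phenoxide delivers formaldehyde to the only free ortho position and the salicyl alcohol 2 is oxidised in the flask by hydride transfer to a second formaldehyde, the allyl group being inert.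

Step 2
Reactants: 3 5-allyl-2-hydroxy-3-methoxybenzaldehyde
Product: 4 5-allyl-2-(benzyloxy)-3-methoxybenzaldehyde
Conditions: BnBr, K2CO3, DMF, rt
Reagents that add atoms: benzyl bromide BrCc1ccccc1
Why: Williamson ether synthesis on the acidic salicylaldehyde phenol, a benzyl ether being chosen because it cannot migrate to a neighbouring alkoxide, survives every later step and leaves by hydrogenolysis.

Step 3
Reactants: 4 5-allyl-2-(benzyloxy)-3-methoxybenzaldehyde
Product: 5 ethyl (E)-3-[5-allyl-2-(benzyloxy)-3-methoxyphenyl]prop-2-enoate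
Conditions: Ph3P=CHCO2Et, toluene, 80 °C
Reagents that add atoms: ethyl (triphenylphosphoranylidene)acetate CCOC(=O)C=P(c1ccccc1)(c1ccccc1)c1ccccc1
Why: Wittig olefination with a stabilised ylide, which should give the E-enoate and does not touch the allyl group.

Step 4
Reactants: 5 ethyl (E)-3-[5-allyl-2-(benzyloxy)-3-methoxyphenyl]prop-2-enoate
Product: 6 (E)-3-[5-allyl-2-(benzyloxy)-3-methoxyphenyl]prop-2-en-1-ol
Conditions: i-Bu2AlH, CH2Cl2, −78 °C
Reagents that add atoms: none
Why: Ester reduction with i-Bu2AlH at low temperature is a 1,2-reduction that leaves both the conjugated and the isolated alkene in place.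

Step 5
Reactants: 6 (E)-3-[5-allyl-2-(benzyloxy)-3-methoxyphenyl]prop-2-en-1-ol
Product: 7 [(2R,3R)-3-[5-allyl-2-(benzyloxy)-3-methoxyphenyl]oxiran-2-yl]methanol
Conditions: Ti(OiPr)4 (cat.), D-(−)-diisopropyl tartrate (cat.), t-BuOOH, 4 Å molecular sieves, CH2Cl2, −20 °C
Reagents that add atoms: tert-butyl hydroperoxide CC(C)(C)OO
Why: Sharpless asymmetric epoxidation, in which the titanium–D-tartrate complex binds the allylic hydroxyl and delivers oxygen to one face of the E-alkene, setting C-2 and C-3 as (2R,3R) by reagent control, while the allyl group, lacking a directing hydroxyl, is not epoxidised.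

Step 6
Reactants: 7 [(2R,3R)-3-[5-allyl-2-(benzyloxy)-3-methoxyphenyl]oxiran-2-yl]methanol
Product: 8 tert-butyl{[(2R,3R)-3-[5-allyl-2-(benzyloxy)-3-methoxyphenyl]oxiran-2-yl]methoxy}dimethylsilane
Conditions: TBSCl, imidazole, DMF, 0 °C to rt
Reagents that add atoms: tert-butyldimethylsilyl chloride CC(C)(C)[Si](C)(C)Cl
Why: Standard silylation of the primary alcohol, needed because the following rearrangement operates on the epoxy silyl ether.

Step 7
Reactants: 8 tert-butyl{[(2R,3R)-3-[5-allyl-2-(benzyloxy)-3-methoxyphenyl]oxiran-2-yl]methoxy}dimethylsilane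
Product: 9 (2R)-2-[5-allyl-2-(benzyloxy)-3-methoxyphenyl]-3-(tert-butyldimethylsilyloxy)propanal
Conditions: MeAl(OC6H2-4-Br-2,6-tBu2)2 (from Me3Al and 4-bromo-2,6-di-tert-butylphenol), CH2Cl2, −78 °C; crude aldehyde used at once
Reagents that add atoms: none
Why: Lewis-acid-promoted epoxy silyl ether rearrangement (a semipinacol-type 1,2-shift), in which the bulky aluminium phenoxide opens the epoxide at the benzylic C-3 and the silyloxymethyl carbon migrates to C-3 anti to the departing oxygen, so that inversion at that carbon gives the (2R)-aldehyde, 3-aryl epoxy silyl ethers being a substrate class for which this shift is established.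

Step 8
Reactants: 10 4-bromo-2-methoxyphenol
Product: 11 1-(benzyloxy)-4-bromo-2-methoxybenzene
Conditions: BnBr, K2CO3, DMF, rt
Reagents that add atoms: benzyl bromide BrCc1ccccc1
Why: Williamson ether synthesis, giving the ring C phenol the same protecting group as rings A and B.

Step 9
Reactants: 9 (2R)-2-[5-allyl-2-(benzyloxy)-3-methoxyphenyl]-3-(tert-butyldimethylsilyloxy)propanal; 11 1-(benzyloxy)-4-bromo-2-methoxybenzene
Product: 13 (1R,2R)-2-[5-allyl-2-(benzyloxy)-3-methoxyphenyl]-1-[4-(benzyloxy)-3-methoxyphenyl]-3-(tert-butyldimethylsilyloxy)propan-1-ol, via [4-(benzyloxy)-3-methoxyphenyl]magnesium bromide 12 (not isolated)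
Conditions: 11, Mg, THF, rt; CeCl3 (additive), THF, −78 °C; then 9, −78 °C; aqueous work-up
Reagents that add atoms: none
Why: Grignard formation and CeCl3-modified 1,2-addition to the aldehyde, the low basicity of the cerium-modified reagent at −78 °C limiting enolisation of the α-aryl aldehyde, with Felkin–Anh control (ring B anti to the incoming aryl group, attack past the small hydrogen) expected to set C-1 as R and give the (1R,2R) isomer.

Step 10
Reactants: 13 (1R,2R)-2-[5-allyl-2-(benzyloxy)-3-methoxyphenyl]-1-[4-(benzyloxy)-3-methoxyphenyl]-3-(tert-butyldimethylsilyloxy)propan-1-ol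
Product: 14 (1R,2R)-2-[5-allyl-2-(benzyloxy)-3-methoxyphenyl]-1-[4-(benzyloxy)-3-methoxyphenyl]-1,3-bis(tert-butyldimethylsilyloxy)propane
Conditions: TBSOTf, 2,6-lutidine, CH2Cl2, −78 to 0 °C
Reagents that add atoms: tert-butyldimethylsilyl triflate CC(C)(C)[Si](C)(C)OS(=O)(=O)C(F)(F)F
Why: Silylation of a hindered secondary benzylic alcohol with the silyl triflate, which masks the hydroxyl against acylation in step 11 and alkoxide formation in step 15.

Step 11
Reactants: 14 (1R,2R)-2-[5-allyl-2-(benzyloxy)-3-methoxyphenyl]-1-[4-(benzyloxy)-3-methoxyphenyl]-1,3-bis(tert-butyldimethylsilyloxy)propane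
Product: 15 2,2-dichloro-3-(ArB-methyl)cyclobutan-1-one (both C-3 epimers)
Conditions: Cl3CCOCl, Zn–Cu couple, Et2O–DME, rt
Reagents that add atoms: trichloroacetyl chloride ClC(Cl)(Cl)C(Cl)=O
Why: Thermal [2+2] cycloaddition of dichloroketene, made in the flask, to the terminal alkene with the carbonyl carbon bonding to the terminal CH2, DME tying up ZnCl2 and the new ring stereocentre being of no consequence because it disappears in step 12.

Step 12
Reactants: 15 2,2-dichloro-3-(ArB-methyl)cyclobutan-1-one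
Product: 16 3-(ArB-methyl)cyclobutan-1-one
Conditions: Zn, NH4Cl, MeOH, rt
Reagents that add atoms: none
Why: Reductive dehalogenation of the α,α-dichloro ketone by zinc under buffered conditions that spare the silyl ethers, giving the symmetrical 3-substituted cyclobutanone.

Step 13
Reactants: 16 3-(ArB-methyl)cyclobutan-1-one
Product: 18 (4R)-4-(ArB-methyl)oxolan-2-one, via Criegee adduct 17 (not isolated)
Conditions: Sc(OTf)3 (10 mol%), chiral N,N'-dioxide ligand (pipecolic acid-derived bis-anilide, 10 mol%, enantiomer chosen for 4R), m-CPBA, EtOAc, −20 °C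
Reagents that add atoms: 3-chloroperoxybenzoic acid OOC(=O)c1cccc(Cl)c1
Why: The Sc(OTf)3–N,N'-dioxide complex binds the strained carbonyl, m-CPBA adds to give Criegee adduct 17, and the ring CH2 lying antiperiplanar to the O–O bond shifts from carbon to oxygen as 3-chlorobenzoate leaves, which makes the O–C-gamma bond (Baeyer–Villiger oxidation). The closest known reaction type is the catalytic asymmetric Baeyer–Villiger desymmetrisation of prochiral 3-substituted cyclobutanones with chiral Lewis acid–peracid or chiral phosphoric acid–H2O2 systems. The five-membered lactone ring arises by ring expansion, a 1,2-shift that inserts oxygen into the four-membered ring, and not by closure of an open chain. The new stereocentre C-beta (4R) is controlled by the chiral ligand on scandium, which fixes the conformation of the bound adduct and so selects the CH2 group that is aligned for migration, the distant side-chain centres being expected to have little influence. The step needs only this choice between the two ring CH2 groups (enantiotopic in the ring, strictly diastereotopic here), since both are methylenes of a locally symmetric ketone and no regiochemical question arises. Chemoselectivity over the electron-rich arenes and benzyl ethers is secured by the ring strain that lets the cyclobutanone react at low temperature.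

Step 14
Reactants: 19 [4-(benzyloxy)-3-methoxyphenyl]methanol
Product: 20 1-(benzyloxy)-4-(bromomethyl)-2-methoxybenzene
Conditions: PBr3, Et2O, 0 °C
Reagents that add atoms: phosphorus tribromide BrP(Br)Br
Why: Conversion of a benzylic alcohol into the bromide by nucleophilic substitution of its phosphite ester, the labile bromide being used fresh.

Step 15
Reactants: 18 (4R)-4-(ArB-methyl)oxolan-2-one; 20 1-(benzyloxy)-4-(bromomethyl)-2-methoxybenzene
Product: 22 (3R,4R)-3-[4-(benzyloxy)-3-methoxybenzyl]-4-(ArB-methyl)oxolan-2-one, via lithium lactone enolate 21 (not isolated)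
Conditions: LiN(SiMe3)2, THF, −78 °C; then 20, DMPU, −78 to −40 °C
Reagents that add atoms: none
Why: SN2 alkylation of the lactone lithium enolate with a benzylic bromide, the electrophile approaching the enolate face opposite the C-beta substituent so that C-alpha is set as R, trans to C-beta, by substrate control.

Step 16
Reactants: 22 (3R,4R)-3-[4-(benzyloxy)-3-methoxybenzyl]-4-(ArB-methyl)oxolan-2-one
Product: 23 (3R,4R)-3-[4-(benzyloxy)-3-methoxybenzyl]-4-{4-(benzyloxy)-3-[(1R,2R)-1-[4-(benzyloxy)-3-methoxyphenyl]-1,3-dihydroxypropan-2-yl]-5-methoxybenzyl}oxolan-2-one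
Conditions: HF·pyridine, pyridine, THF, 0 °C to rt
Reagents that add atoms: none
Why: Fluoride-mediated cleavage of both silyl ethers, placed before debenzylation so that no free phenol is present while the benzylic alcohol is exposed to HF.

Step 17
Reactants: 23 (3R,4R)-3-[4-(benzyloxy)-3-methoxybenzyl]-4-{4-(benzyloxy)-3-[(1R,2R)-1-[4-(benzyloxy)-3-methoxyphenyl]-1,3-dihydroxypropan-2-yl]-5-methoxybenzyl}oxolan-2-one
Product: 24 CNP0109231.2, (3R,4R)-4-{4-hydroxy-3-[(1R,2R)-1,3-dihydroxy-1-(4-hydroxy-3-methoxyphenyl)propan-2-yl]-5-methoxybenzyl}-3-(4-hydroxy-3-methoxybenzyl)oxolan-2-one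
Conditions: H2 (1 atm), 10% Pd/C, EtOAc, rt
Reagents that add atoms: none
Why: Catalytic hydrogenolysis of the three aryl benzyl ethers under neutral conditions, which normally spare secondary benzylic alcohols and the lactone.

**Compound list**

1 | eugenol (4-allyl-2-methoxyphenol) | C=CCc1ccc(O)c(OC)c1 | starting material
2 | 4-allyl-2-(hydroxymethyl)-6-methoxyphenol | C=CCc1cc(CO)c(O)c(OC)c1 | intermediate
3 | 5-allyl-2-hydroxy-3-methoxybenzaldehyde | C=CCc1cc(C=O)c(O)c(OC)c1 | intermediate
4 | 5-allyl-2-(benzyloxy)-3-methoxybenzaldehyde | C=CCc1cc(C=O)c(OCc2ccccc2)c(OC)c1 | intermediate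
5 | ethyl (E)-3-[5-allyl-2-(benzyloxy)-3-methoxyphenyl]prop-2-enoate | C=CCc1cc(/C=C/C(=O)OCC)c(OCc2ccccc2)c(OC)c1 | intermediate
6 | (E)-3-[5-allyl-2-(benzyloxy)-3-methoxyphenyl]prop-2-en-1-ol | C=CCc1cc(/C=C/CO)c(OCc2ccccc2)c(OC)c1 | intermediate
7 | [(2R,3R)-3-[5-allyl-2-(benzyloxy)-3-methoxyphenyl]oxiran-2-yl]methanol | OC[C@H]1O[C@@H]1c1cc(CC=C)cc(OC)c1OCc1ccccc1 | intermediate
8 | tert-butyl{[(2R,3R)-3-[5-allyl-2-(benzyloxy)-3-methoxyphenyl]oxiran-2-yl]methoxy}dimethylsilane | CC(C)(C)[Si](C)(C)OC[C@H]1O[C@@H]1c1cc(CC=C)cc(OC)c1OCc1ccccc1 | intermediate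
9 | (2R)-2-[5-allyl-2-(benzyloxy)-3-methoxyphenyl]-3-(tert-butyldimethylsilyloxy)propanal | O=C[C@@H](CO[Si](C)(C)C(C)(C)C)c1cc(CC=C)cc(OC)c1OCc1ccccc1 | intermediate
10 | 4-bromo-2-methoxyphenol | COc1cc(Br)ccc1O | starting material
11 | 1-(benzyloxy)-4-bromo-2-methoxybenzene | COc1cc(Br)ccc1OCc1ccccc1 | intermediate
12 | [4-(benzyloxy)-3-methoxyphenyl]magnesium bromide | COc1cc([Mg]Br)ccc1OCc1ccccc1 | intermediate
13 | (1R,2R)-2-[5-allyl-2-(benzyloxy)-3-methoxyphenyl]-1-[4-(benzyloxy)-3-methoxyphenyl]-3-(tert-butyldimethylsilyloxy)propan-1-ol | C=CCc1cc(OC)c(OCc2ccccc2)c([C@H](CO[Si](C)(C)C(C)(C)C)[C@@H](O)c2ccc(OCc3ccccc3)c(OC)c2)c1 | intermediate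
14 | (1R,2R)-2-[5-allyl-2-(benzyloxy)-3-methoxyphenyl]-1-[4-(benzyloxy)-3-methoxyphenyl]-1,3-bis(tert-butyldimethylsilyloxy)propane | C=CCc1cc(OC)c(OCc2ccccc2)c([C@H](CO[Si](C)(C)C(C)(C)C)[C@@H](O[Si](C)(C)C(C)(C)C)c2ccc(OCc3ccccc3)c(OC)c2)c1 | intermediate
15 | 2,2-dichloro-3-(ArB-methyl)cyclobutan-1-one, both C-3 epimers | O=C1CC(Cc2cc(OC)c(OCc3ccccc3)c([C@H](CO[Si](C)(C)C(C)(C)C)[C@@H](O[Si](C)(C)C(C)(C)C)c3ccc(OCc4ccccc4)c(OC)c3)c2)C1(Cl)Cl | intermediate
16 | 3-(ArB-methyl)cyclobutan-1-one | O=C1CC(Cc2cc(OC)c(OCc3ccccc3)c([C@H](CO[Si](C)(C)C(C)(C)C)[C@@H](O[Si](C)(C)C(C)(C)C)c3ccc(OCc4ccccc4)c(OC)c3)c2)C1 | intermediate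
17 | Criegee adduct, 1-hydroxy-3-(ArB-methyl)cyclobutyl 3-chloroperoxybenzoate | OC1(OOC(=O)c2cccc(Cl)c2)CC(Cc2cc(OC)c(OCc3ccccc3)c([C@H](CO[Si](C)(C)C(C)(C)C)[C@@H](O[Si](C)(C)C(C)(C)C)c3ccc(OCc4ccccc4)c(OC)c3)c2)C1 | intermediate
18 | (4R)-4-(ArB-methyl)oxolan-2-one | O=C1C[C@@H](Cc2cc(OC)c(OCc3ccccc3)c([C@H](CO[Si](C)(C)C(C)(C)C)[C@@H](O[Si](C)(C)C(C)(C)C)c3ccc(OCc4ccccc4)c(OC)c3)c2)CO1 | intermediate
19 | [4-(benzyloxy)-3-methoxyphenyl]methanol | COc1cc(CO)ccc1OCc1ccccc1 | starting material
20 | 1-(benzyloxy)-4-(bromomethyl)-2-methoxybenzene | COc1cc(CBr)ccc1OCc1ccccc1 | intermediate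
21 | lithium enolate of 18, lithium (4R)-4-(ArB-methyl)-4,5-dihydrofuran-2-olate | [Li]OC1=C[C@@H](Cc2cc(OC)c(OCc3ccccc3)c([C@H](CO[Si](C)(C)C(C)(C)C)[C@@H](O[Si](C)(C)C(C)(C)C)c3ccc(OCc4ccccc4)c(OC)c3)c2)CO1 | intermediate
22 | (3R,4R)-3-[4-(benzyloxy)-3-methoxybenzyl]-4-(ArB-methyl)oxolan-2-one | COc1cc(C[C@H]2C(=O)OC[C@@H]2Cc2cc(OC)c(OCc3ccccc3)c([C@H](CO[Si](C)(C)C(C)(C)C)[C@@H](O[Si](C)(C)C(C)(C)C)c3ccc(OCc4ccccc4)c(OC)c3)c2)ccc1OCc1ccccc1 | intermediate
23 | (3R,4R)-3-[4-(benzyloxy)-3-methoxybenzyl]-4-{4-(benzyloxy)-3-[(1R,2R)-1-[4-(benzyloxy)-3-methoxyphenyl]-1,3-dihydroxypropan-2-yl]-5-methoxybenzyl}oxolan-2-one | COc1cc(C[C@H]2C(=O)OC[C@@H]2Cc2cc(OC)c(OCc3ccccc3)c([C@H](CO)[C@@H](O)c3ccc(OCc4ccccc4)c(OC)c3)c2)ccc1OCc1ccccc1 | intermediate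
24 | CNP0109231.2, (3R,4R)-4-{4-hydroxy-3-[(1R,2R)-1,3-dihydroxy-1-(4-hydroxy-3-methoxyphenyl)propan-2-yl]-5-methoxybenzyl}-3-(4-hydroxy-3-methoxybenzyl)oxolan-2-one | COc1cc(C[C@H]2C(=O)OC[C@@H]2Cc2cc(OC)c(O)c([C@H](CO)[C@@H](O)c3ccc(O)c(OC)c3)c2)ccc1O | target

**Step count and risks**

Total steps: 17. Longest linear sequence: 15 steps (eugenol to the target through steps 1–7, 9–13 and 15–17).

Steps most likely to fail:

1. Step 13, the ring expansion. The catalyst may discriminate only weakly between the two ring CH2 groups, because the substituent at C-3 is an arylmethyl and not an aryl group, so that both C-beta epimers form. Some arene oxidation by the peracid is a lesser concern. Fallback, from 16 back to 18: desymmetrise the ketone by enantioselective deprotonation instead of oxygen insertion. Treatment of 16 with one enantiomer of C2-symmetric lithium bis(1-phenylethyl)amide, chosen so that the CH2 destined to become C-gamma is deprotonated, in the presence of Me3SiCl in THF at −100 °C should give the silyl enol ether (3R)-3-(ArB-methyl)-1-(trimethylsilyloxy)cyclobut-1-ene F1. Ozonolysis of its only C=C bond (O3, CH2Cl2–MeOH, −78 °C) with NaBH4 work-up should give the hydroxy acid (3R)-4-hydroxy-3-(ArB-methyl)butanoic acid F2, which closes to lactone 18 on mild acidification.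

2. Step 9, the aryl addition. The basic aryl-metal may enolise the α-aryl aldehyde or eliminate silanol from it, which erodes the C-2 centre. Facial control may also be weak, for instance if the ortho-benzyloxy group of ring B chelates the metal, giving both C-1 epimers. Fallback, from 4 back to 14: bring ring C in before the rearrangement, so that both centres come from a stereospecific shift and no nucleophile is added to a labile aldehyde.
   - Claisen–Schmidt condensation of 4 with purchased 1-[4-(benzyloxy)-3-methoxyphenyl]ethanone (NaOH, EtOH, rt) should give the chalcone (E)-3-[5-allyl-2-(benzyloxy)-3-methoxyphenyl]-1-[4-(benzyloxy)-3-methoxyphenyl]prop-2-en-1-one F3.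
   - Asymmetric nucleophilic epoxidation under Juliá–Colonna conditions (poly-L-leucine, urea–H2O2, DBU, THF) should give the (2R,3S)-epoxy ketone F4.
   - Chelation-controlled reduction with Zn(BH4)2 (Et2O, −20 °C) is expected to give the erythro (1S,2S,3S)-epoxy alcohol F5, which is silylated (TBSCl, imidazole, DMF) to the epoxy silyl ether F6.
   - The aluminium-promoted rearrangement of step 7 (MeAl(OC6H2-4-Br-2,6-tBu2)2, CH2Cl2, −78 °C) would then move the α-silyloxybenzyl carbon to the ring B benzylic carbon, with inversion there and retention in the migrating carbon, to give the (2S,3R)-aldehyde F7.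
   - F7 is reduced at once (NaBH4, MeOH, 0 °C) to the (2R,3R)-primary alcohol F8, and silylation (TBSCl, imidazole, DMF) gives 14.

3. Step 17, the final hydrogenolysis. Once ring C is debenzylated, its benzylic hydroxyl is para to a free phenol and may be lost by over-reduction. Traces of acid on the catalyst could also close the ring B phenol onto that carbon to give a dihydrobenzofuran. Fallback, from 22 to 24: reverse the order of the two deprotections. Hydrogenolysis of 22 (H2, 10% Pd/C, EtOAc, rt) while the benzylic oxygen still carries its silyl group should give the triphenol bis-silyl ether F9, and buffered fluoride (Et3N·3HF, MeCN–THF, rt) then frees the diol to give 24.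

**Further compounds**

F1 | step 13 | (3R)-3-(ArB-methyl)-1-(trimethylsilyloxy)cyclobut-1-ene | C[Si](C)(C)OC1=C[C@H](Cc2cc(OC)c(OCc3ccccc3)c([C@H](CO[Si](C)(C)C(C)(C)C)[C@@H](O[Si](C)(C)C(C)(C)C)c3ccc(OCc4ccccc4)c(OC)c3)c2)C1
F2 | step 13 | (3R)-4-hydroxy-3-(ArB-methyl)butanoic acid | OC(=O)C[C@@H](Cc1cc(OC)c(OCc2ccccc2)c([C@H](CO[Si](C)(C)C(C)(C)C)[C@@H](O[Si](C)(C)C(C)(C)C)c2ccc(OCc3ccccc3)c(OC)c2)c1)CO
F3 | step 9 | (E)-3-[5-allyl-2-(benzyloxy)-3-methoxyphenyl]-1-[4-(benzyloxy)-3-methoxyphenyl]prop-2-en-1-one | COc1cc(C(=O)/C=C/c2cc(CC=C)cc(OC)c2OCc2ccccc2)ccc1OCc1ccccc1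
F4 | step 9 | [(2R,3S)-3-[5-allyl-2-(benzyloxy)-3-methoxyphenyl]oxiran-2-yl][4-(benzyloxy)-3-methoxyphenyl]methanone | COc1cc(C(=O)[C@@H]2O[C@H]2c2cc(CC=C)cc(OC)c2OCc2ccccc2)ccc1OCc1ccccc1
F5 | step 9 | (S)-[(2S,3S)-3-[5-allyl-2-(benzyloxy)-3-methoxyphenyl]oxiran-2-yl][4-(benzyloxy)-3-methoxyphenyl]methanol | COc1cc([C@H](O)[C@@H]2O[C@H]2c2cc(CC=C)cc(OC)c2OCc2ccccc2)ccc1OCc1ccccc1
F6 | step 9 | tert-butyldimethylsilyl ether of F5, (S)-carbinol, (2R,3S)-oxirane | COc1cc([C@H](O[Si](C)(C)C(C)(C)C)[C@@H]2O[C@H]2c2cc(CC=C)cc(OC)c2OCc2ccccc2)ccc1OCc1ccccc1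
F7 | step 9 | (2S,3R)-2-[5-allyl-2-(benzyloxy)-3-methoxyphenyl]-3-[4-(benzyloxy)-3-methoxyphenyl]-3-(tert-butyldimethylsilyloxy)propanal | C=CCc1cc(OC)c(OCc2ccccc2)c([C@H](C=O)[C@@H](O[Si](C)(C)C(C)(C)C)c2ccc(OCc3ccccc3)c(OC)c2)c1
F8 | step 9 | (2R,3R)-2-[5-allyl-2-(benzyloxy)-3-methoxyphenyl]-3-[4-(benzyloxy)-3-methoxyphenyl]-3-(tert-butyldimethylsilyloxy)propan-1-ol | C=CCc1cc(OC)c(OCc2ccccc2)c([C@H](CO)[C@@H](O[Si](C)(C)C(C)(C)C)c2ccc(OCc3ccccc3)c(OC)c2)c1
F9 | step 17 | (3R,4R)-4-{3-[(1R,2R)-1,3-bis(tert-butyldimethylsilyloxy)-1-(4-hydroxy-3-methoxyphenyl)propan-2-yl]-4-hydroxy-5-methoxybenzyl}-3-(4-hydroxy-3-methoxybenzyl)oxolan-2-one | COc1cc(C[C@H]2C(=O)OC[C@@H]2Cc2cc(OC)c(O)c([C@H](CO[Si](C)(C)C(C)(C)C)[C@@H](O[Si](C)(C)C(C)(C)C)c3ccc(O)c(OC)c3)c2)ccc1O
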